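I was asked what stood in the flask at 5.0 h, with 2.0 mM of X and 4.00 mM of D: how much X had reacted, how much Z there was, and what, if anything, had brought it to rest.

| flask | X | D | remark | time |
|---|---|---|---|---|
| south-west | 2 mM | 2 mM | run made earlier |  |
| south | 2 mM | 8 mM | run made earlier |  |
| flask | 2.0 mM | 4.00 mM |  | 5.0 h |

| run | time / h | X / % | Z / % |
|---|---|---|---|
| south-west | 0.500 | 2 | 6 |
| south-west | 1.50 | 0 | 5 |
| south-west | 3.00 | 0 | 5 |
| south-west | 4.00 | 4 | 8 |
| south-west | 6.00 | 7 | 6 |
| south | 0.500 | 0 | 26 |
| south | 1.50 | 0 | 32 |
| south | 3.00 | 3 | 29 |
| south | 4.00 | 1 | 27 |
| south | 6.00 | 0 | 29 |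

(scatter of a reading: 2 percentage points)

- the reaction counts as stopped when no species that holds the X changes by six tenths of a point or more over the second half of the time

- which holds at 5.0 h: what has brought the reaction to rest, or that it has not come to rest (it is still moving / all of X has reacted / forward and back rates have come level / D has run out first)
- how much of the X has reacted by 5.0 h
- how much Z there is at 5.0 h, in percent of the X charged

The two earlier runs look nearly the same, with the same charge of X, yet Z lay flat near 6% in the south-west run and near 29% in the south run. Both levels were flat over the hours, so I looked to the D charge. I took it that each X reacted costs one D and that the part of X ending as Z costs a second. With D in excess, the south run gives that part as its mean Z, 28.6%. So my D demand, the D needed to carry Z to that share, in percent of the X charged, was 129%; it is a limiting-reagent test.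

The south-west run held 2 mM of D, less than 129% of its X, so it fell short and Z stayed low. The south run held 8 mM, more than its demand, as reading the share from it requires. The flask needed 2.58 mM and held 4.00 mM, so I placed it with the south run, with Z near 28.6%. X in the south run read 0% at 6.00 h, so I expected the flask to come to rest the same way, with its X reacted.

The forecast said that all of X has reacted, with 99% reacted and Z at 14%, from “an apparent order in D of about 1.3”. We agreed on the end and parted on Z.

The flask gave Z at 27.6%, 14 percentage points above the forecast, with 100% of X reacted, and the end was that all of X has reacted.

    X + D → Q (k = 12.0 /M/s)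
    D + Q → J (k = 2.29 /M/s)
    X + D → E (k = 31.4 /M/s)
    J → Z (k = 0.00873 /s)
    D → G (k = 5.31 × 10⁻⁵ /s)
    X ⇌ L (K = 4.70, k = 0.00287 /s)

Lowering D in this flask, Z had moved by 5 points at 2.48 mM, below the demand of 2.58 mM. The neighbouring flask with 5.0 mM of X under the same D had a demand of 6.45 mM, above its 4.00 mM. There D stood at 0% of its charge at 5.00 h, Q held 20.6% of the X charged, and Z reached 1.18%.

The readings are simulated on assumed constants, and the scatter is random.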